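Retrosynthesis: remove the O3 silyl group and the C6 ester; cut C5–C6 (ring closure); cut the lactone bond C12–O8 and then C7–C8 (aldol); cut C3–C4 (iodo-aldol); cut C1–C2 and C10–C14 (carboalumination, epoxide opening).
Forward: the C8–C3 chain is grown from a butynyl silyl ether; C4, C5 and C15 arrive as an iodoalkene in a three-component iodo-aldol; the lactone (ring O–C8–C7–C11–C12) is built by an auxiliary aldol with an itaconyl unit; the ten-membered carbocycle (C1–C10) is closed last.
Enabling feature: C6 is an allylic carbinol carbon bonded to C5, the hydrogen-bearing carbon of the C4=C5 alkene, with C15 and C6 cis. This maps onto a (E)-iodoalkene and a formyl group, two electrophilic carbons that are joined after polarity reversal at C5 by divalent chromium; the trans-fused lactone and the two E alkenes pre-fold the chain.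
Stereochemistry: C3 by catalyst control in the iodo-aldol; C7 and C8 by the (R)-thiazolidinethione auxiliary (syn aldol, hence trans lactone); C6 in the ring closure (substrate control); the ester centres from (R)-2-methylbutanoic acid; C1=C10 from syn carboalumination and C4=C5 from the Z-iodoalkene.
Key step: step 14

Remark: germacrane numbering (C1–C15; lactone carbonyl C12, exocyclic methylene C13) is used for all intermediates.
Remark: both acyl groups are (R)-2-methylbutanoyl as drawn, and (R)-2-methylbutanoic acid is taken as a commercial compound.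
Remark: the enantiomer of the oxazaborolidinium catalyst in step 3 is chosen to direct attack to the Si face of aldehyde 4.

Step 1
Reactants: 1 tert-butyl(but-3-yn-1-yloxy)dimethylsilane
Product: 3 (3E)-6-{[tert-butyl(dimethyl)silyl]oxy}-4-methylhex-3-en-1-ol, via alkenylalane 2 (not isolated)
Conditions: AlMe3 (2 equiv), Cp2ZrCl2 (0.2 equiv), CH2Cl2, 0 °C to rt; volatiles removed; n-BuLi, hexane, 0 °C; ethylene oxide, THF, −78 °C to rt; aq. HCl
Reagents that add atoms: trimethylaluminium, C[Al](C)C; ethylene oxide, C1CO1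
Why: Zirconium-catalysed syn-carboalumination (Negishi carboalumination) places CH3 on C10 and aluminium on C1 of the terminal alkyne, and the derived lithium alanate opens ethylene oxide with retention of the alkene geometry, which fixes the E C1=C10 alkene.

Step 2
Reactants: 3 (3E)-6-{[tert-butyl(dimethyl)silyl]oxy}-4-methylhex-3-en-1-ol
Product: 4 (3E)-6-{[tert-butyl(dimethyl)silyl]oxy}-4-methylhex-3-enal
Conditions: Dess–Martin periodinane, NaHCO3, CH2Cl2, 0 °C; used crude
Reagents that add atoms: none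
Why: Dess–Martin oxidation of the primary alcohol under buffered, non-basic conditions should give the β,γ-unsaturated aldehyde without migration of the C1=C10 double bond into conjugation.

Step 3
Reactants: 4 (3E)-6-{[tert-butyl(dimethyl)silyl]oxy}-4-methylhex-3-enal; 5 ethyl propiolate
Product: 7 ethyl (2Z,3R,5E)-8-{[tert-butyl(dimethyl)silyl]oxy}-3-hydroxy-2-(iodomethylidene)-6-methyloct-5-enoate, via trimethylsilyl ether 6 (not isolated)
Conditions: Me3SiI (1.2 equiv), chiral oxazaborolidinium triflimide catalyst [from 3,3-diphenyl-1-(2-methylphenyl)tetrahydro-1H,3H-pyrrolo[1,2-c][1,3,2]oxazaborole and HNTf2] (20 mol %, the enantiomer that gives 7), CH2Cl2, −78 °C; then dilute HCl, THF, 0 °C (brief)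
Reagents that add atoms: iodotrimethylsilane, C[Si](C)(C)I
Why: In this catalytic enantioselective three-component iodo-aldol coupling (the β-iodo Morita–Baylis–Hillman equivalent) iodide adds to the silyl-activated propiolate and the resulting β-iodoallenoate attacks the catalyst-bound aldehyde through its α-carbon on the Si face, which should set C3 as R and give the Z-iodoalkene (iodine cis to the ester carbon C15).

Step 4
Reactants: 7 ethyl (2Z,3R,5E)-8-{[tert-butyl(dimethyl)silyl]oxy}-3-hydroxy-2-(iodomethylidene)-6-methyloct-5-enoate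
Product: 8 ethyl (2Z,3R,5E)-3,8-bis{[tert-butyl(dimethyl)silyl]oxy}-2-(iodomethylidene)-6-methyloct-5-enoate
Conditions: tBuMe2SiOTf, 2,6-lutidine, CH2Cl2, −78 °C
Reagents that add atoms: tert-butyldimethylsilyl trifluoromethanesulfonate, CC(C)(C)[Si](C)(C)OS(=O)(=O)C(F)(F)F
Why: Silyl ether protection of the secondary allylic alcohol with the silyl triflate and a hindered base proceeds at −78 °C without touching the ester or the iodoalkene.

Step 5
Reactants: 8 ethyl (2Z,3R,5E)-3,8-bis{[tert-butyl(dimethyl)silyl]oxy}-2-(iodomethylidene)-6-methyloct-5-enoate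
Product: 9 (2E,3R,5E)-3,8-bis{[tert-butyl(dimethyl)silyl]oxy}-2-(iodomethylidene)-6-methyloct-5-en-1-ol
Conditions: iBu2AlH (2.5 equiv), CH2Cl2, −78 °C; aq. KNaC4H4O6
Reagents that add atoms: none
Why: iBu2AlH reduces the conjugated ester by 1,2-addition to the allylic alcohol (ester reduction) while the alkenyl iodide and the silyl ethers are inert at −78 °C.

Step 6
Reactants: 9 (2E,3R,5E)-3,8-bis{[tert-butyl(dimethyl)silyl]oxy}-2-(iodomethylidene)-6-methyloct-5-en-1-ol; 10 (2R)-2-methylbutanoic acid
Product: 11 [(2E,3R,5E)-3,8-bis{[tert-butyl(dimethyl)silyl]oxy}-2-(iodomethylidene)-6-methyloct-5-en-1-yl] (2R)-2-methylbutanoate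
Conditions: N,N'-diisopropylcarbodiimide, DMAP (0.1 equiv), CH2Cl2, 0 °C to rt
Reagents that add atoms: none
Why: Steglich esterification of the primary allylic alcohol installs the C15 ester of the target, which also protects O15 in all later steps, and a simple α-alkyl acid is not expected to epimerise under carbodiimide activation.

Step 7
Reactants: 11 [(2E,3R,5E)-3,8-bis{[tert-butyl(dimethyl)silyl]oxy}-2-(iodomethylidene)-6-methyloct-5-en-1-yl] (2R)-2-methylbutanoate
Product: 12 [(2E,3R,5E)-3-{[tert-butyl(dimethyl)silyl]oxy}-8-hydroxy-2-(iodomethylidene)-6-methyloct-5-en-1-yl] (2R)-2-methylbutanoate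
Conditions: HF·pyridine, pyridine, THF, 0 °C
Reagents that add atoms: none
Why: Fluoride-mediated desilylation with buffered HF·pyridine is faster at the unhindered primary silyl ether (O8) than at the secondary allylic one (O3), so that only the C8 alcohol should be freed.

Step 8
Reactants: 12 [(2E,3R,5E)-3-{[tert-butyl(dimethyl)silyl]oxy}-8-hydroxy-2-(iodomethylidene)-6-methyloct-5-en-1-yl] (2R)-2-methylbutanoate
Product: 13 [(2E,3R,5E)-3-{[tert-butyl(dimethyl)silyl]oxy}-2-(iodomethylidene)-6-methyl-8-oxooct-5-en-1-yl] (2R)-2-methylbutanoate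
Conditions: Dess–Martin periodinane, NaHCO3, CH2Cl2, 0 °C; used crude
Reagents that add atoms: none
Why: Dess–Martin oxidation gives the β,γ-unsaturated C8 aldehyde under neutral conditions that leave the ester, the silyl ether and the iodoalkene untouched.

Step 9
Reactants: 14 dimethyl itaconate
Product: 15 3-(methoxycarbonyl)but-3-enoic acid
Conditions: LiOH·H2O (1.0 equiv), THF/H2O, 0 °C; then aq. HCl
Reagents that add atoms: lithium hydroxide, [Li+].[OH-]
Why: Partial saponification (ester hydrolysis) with one equivalent of hydroxide is expected at the non-conjugated ester, which is more electrophilic than the conjugated, α-branched acrylate ester.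

Step 10
Reactants: 15 3-(methoxycarbonyl)but-3-enoic acid; 16 (4R)-4-benzyl-1,3-thiazolidine-2-thione
Product: 17 methyl 4-[(4R)-4-benzyl-2-sulfanylidene-1,3-thiazolidin-3-yl]-2-methylidene-4-oxobutanoate
Conditions: N,N'-dicyclohexylcarbodiimide, DMAP (0.05 equiv), CH2Cl2, 0 °C
Reagents that add atoms: none
Why: Carbodiimide coupling (N-acylation of the thiazolidinethione) gives the activated imide, and low temperature with little DMAP is chosen to avoid migration of the double bond into conjugation.

Step 11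
Reactants: 13 [(2E,3R,5E)-3-{[tert-butyl(dimethyl)silyl]oxy}-2-(iodomethylidene)-6-methyl-8-oxooct-5-en-1-yl] (2R)-2-methylbutanoate; 17 methyl 4-[(4R)-4-benzyl-2-sulfanylidene-1,3-thiazolidin-3-yl]-2-methylidene-4-oxobutanoate
Product: 18 methyl (3R,4S,6E,9R,10E)-3-{[(4R)-4-benzyl-2-sulfanylidene-1,3-thiazolidin-3-yl]carbonyl}-9-{[tert-butyl(dimethyl)silyl]oxy}-4-hydroxy-11-iodo-6-methyl-2-methylidene-10-({[(2R)-2-methylbutanoyl]oxy}methyl)undeca-6,10-dienoate
Conditions: 17, TiCl4 (1.05 equiv), iPr2NEt (1.1 equiv), N-methyl-2-pyrrolidinone (1.1 equiv), CH2Cl2, 0 °C; then 13, −78 °C; aq. NH4Cl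
Reagents that add atoms: none
Why: The titanium Z-enolate of the N-acylthiazolidinethione reacts at its α-carbon C7 with the aldehyde through a non-chelated Zimmerman–Traxler chair (Evans-syn mode of the auxiliary aldol reaction), the (R)-benzyl group fixing the enolate face so that C7 (R) and C8 (S) should arise together.

Step 12
Reactants: 18 methyl (3R,4S,6E,9R,10E)-3-{[(4R)-4-benzyl-2-sulfanylidene-1,3-thiazolidin-3-yl]carbonyl}-9-{[tert-butyl(dimethyl)silyl]oxy}-4-hydroxy-11-iodo-6-methyl-2-methylidene-10-({[(2R)-2-methylbutanoyl]oxy}methyl)undeca-6,10-dienoate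
Product: 19 [(2E,3R,5E)-7-[(2S,3R)-3-{[(4R)-4-benzyl-2-sulfanylidene-1,3-thiazolidin-3-yl]carbonyl}-4-methylidene-5-oxooxolan-2-yl]-3-{[tert-butyl(dimethyl)silyl]oxy}-2-(iodomethylidene)-6-methylhept-5-en-1-yl] (2R)-2-methylbutanoate
Conditions: (1S)-10-camphorsulfonic acid (0.1 equiv), CH2Cl2, rt
Reagents that add atoms: none
Why: Acid-catalysed lactonisation (5-exo-trig transesterification of O8 onto the C12 methyl ester) closes the α-methylene-γ-butyrolactone, and the syn aldol relationship becomes the trans arrangement of the C9 chain and the C6 acyl group.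

Step 13
Reactants: 19 [(2E,3R,5E)-7-[(2S,3R)-3-{[(4R)-4-benzyl-2-sulfanylidene-1,3-thiazolidin-3-yl]carbonyl}-4-methylidene-5-oxooxolan-2-yl]-3-{[tert-butyl(dimethyl)silyl]oxy}-2-(iodomethylidene)-6-methylhept-5-en-1-yl] (2R)-2-methylbutanoate
Product: 20 [(2E,3R,5E)-3-{[tert-butyl(dimethyl)silyl]oxy}-7-[(2S,3R)-3-formyl-4-methylidene-5-oxooxolan-2-yl]-2-(iodomethylidene)-6-methylhept-5-en-1-yl] (2R)-2-methylbutanoate
Conditions: iBu2AlH (1.1 equiv), CH2Cl2, −78 °C, 10 min; aq. KNaC4H4O6; used at once
Reagents that add atoms: none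
Why: The N-acylthiazolidinethione is far more electrophilic than the lactone or the ester and should be reduced by one equivalent of iBu2AlH at −78 °C to an aluminium hemiaminal that releases the aldehyde only on work-up (partial reduction of an activated amide).

Step 14
Reactants: 20 [(2E,3R,5E)-3-{[tert-butyl(dimethyl)silyl]oxy}-7-[(2S,3R)-3-formyl-4-methylidene-5-oxooxolan-2-yl]-2-(iodomethylidene)-6-methylhept-5-en-1-yl] (2R)-2-methylbutanoate
Product: 22 (3R,6R,7S,8S)-3-{[tert-butyl(dimethyl)silyl]oxy}-6-hydroxy-15-{[(2R)-2-methylbutanoyl]oxy}germacra-1(10)E,4E,11(13)-trien-12,8-olide, via alkenylchromium dichloride 21 (not isolated)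
Conditions: CrCl2 (10 equiv), NiCl2 (0.1 equiv), degassed DMSO/THF 3:1, 0.002 M, rt; aqueous work-up
Reagents that add atoms: none
Why: Zerovalent nickel, formed from NiCl2 by divalent chromium, inserts into the C5–I bond and hands the alkenyl group to chromium with retention of geometry (alkenylchromium 21, trivalent chromium), and this nucleophilic C5 adds to the C6 formyl carbon, so that two carbons that are both electrophilic in 20 are joined after polarity reversal at C5. The closest known reaction type is the intramolecular Nozaki–Hiyama–Kishi reaction, an established way to close medium and large carbocycles that contain an E ring alkene. The ten-membered carbocycle (C1–C10) is closed in the 10-exo-trig mode by addition to the exocyclic C6=O bond. The new stereocentre C6 is under substrate control: in the product-like chair–chair fold of the germacrane ring the chromium-bound oxygen points away from the forming ring (anti to C8) and H6 lies antiperiplanar to H7, which should give 6R, and the E-iodoalkene geometry passes unchanged into the ring alkene (C3 and C6 trans, C15 and C6 cis). The step needs chemoselectivity for the aldehyde and cyclisation in preference to oligomerisation: alkenylchromium reagents add to aldehydes but not to lactones, esters or enoates at room temperature, and high dilution together with the trans-lactone and the two E alkenes, which leave few freely rotating bonds between C5 and C6, should secure ring closure.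

Step 15
Reactants: 22 (3R,6R,7S,8S)-3-{[tert-butyl(dimethyl)silyl]oxy}-6-hydroxy-15-{[(2R)-2-methylbutanoyl]oxy}germacra-1(10)E,4E,11(13)-trien-12,8-olide; 10 (2R)-2-methylbutanoic acid
Product: 23 (3R,6R,7R,8S)-3-{[tert-butyl(dimethyl)silyl]oxy}-6,15-bis{[(2R)-2-methylbutanoyl]oxy}germacra-1(10)E,4E,11(13)-trien-12,8-olide
Conditions: N,N'-diisopropylcarbodiimide (2 equiv), DMAP (0.3 equiv), CH2Cl2, rt
Reagents that add atoms: none
Why: Steglich esterification acylates the C6 allylic alcohol, and an acyl shift from O15 to the cis-disposed O6 during step 14 would be harmless because both positions carry the same acyl group after this step.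

Step 16
Reactants: 23 (3R,6R,7R,8S)-3-{[tert-butyl(dimethyl)silyl]oxy}-6,15-bis{[(2R)-2-methylbutanoyl]oxy}germacra-1(10)E,4E,11(13)-trien-12,8-olide
Product: 24 (3R,6R,7R,8S)-3-hydroxy-6,15-bis{[(2R)-2-methylbutanoyl]oxy}germacra-1(10)E,4E,11(13)-trien-12,8-olide
Conditions: HF·pyridine, THF, 0 °C to rt
Reagents that add atoms: none
Why: Fluoride-mediated desilylation with HF·pyridine removes the O3 silyl ether under mildly acidic conditions that spare the α-methylene lactone (no basic fluoride for conjugate addition) and both esters.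

Compound list
1 | tert-butyl(but-3-yn-1-yloxy)dimethylsilane | C#CCCO[Si](C)(C)C(C)(C)C | starting material
2 | [(1E)-4-{[tert-butyl(dimethyl)silyl]oxy}-2-methylbut-1-en-1-yl]dimethylalane | CC(C)(C)[Si](C)(C)OCC/C(C)=C/[Al](C)C | intermediate
3 | (3E)-6-{[tert-butyl(dimethyl)silyl]oxy}-4-methylhex-3-en-1-ol | CC(C)(C)[Si](C)(C)OCC/C(C)=C/CCO | intermediate
4 | (3E)-6-{[tert-butyl(dimethyl)silyl]oxy}-4-methylhex-3-enal | CC(C)(C)[Si](C)(C)OCC/C(C)=C/CC=O | intermediate
5 | ethyl propiolate | C#CC(=O)OCC | starting material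
6 | ethyl (2Z,3R,5E)-8-{[tert-butyl(dimethyl)silyl]oxy}-2-(iodomethylidene)-6-methyl-3-[(trimethylsilyl)oxy]oct-5-enoate | CC(C)(C)[Si](C)(C)OCC/C(C)=C/C[C@@H](O[Si](C)(C)C)/C(C(=O)OCC)=C/I | intermediate
7 | ethyl (2Z,3R,5E)-8-{[tert-butyl(dimethyl)silyl]oxy}-3-hydroxy-2-(iodomethylidene)-6-methyloct-5-enoate | CC(C)(C)[Si](C)(C)OCC/C(C)=C/C[C@@H](O)/C(C(=O)OCC)=C/I | intermediate
8 | ethyl (2Z,3R,5E)-3,8-bis{[tert-butyl(dimethyl)silyl]oxy}-2-(iodomethylidene)-6-methyloct-5-enoate | CC(C)(C)[Si](C)(C)OCC/C(C)=C/C[C@@H](O[Si](C)(C)C(C)(C)C)/C(C(=O)OCC)=C/I | intermediate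
9 | (2E,3R,5E)-3,8-bis{[tert-butyl(dimethyl)silyl]oxy}-2-(iodomethylidene)-6-methyloct-5-en-1-ol (iodine cis to CH2OH) | CC(C)(C)[Si](C)(C)OCC/C(C)=C/C[C@@H](O[Si](C)(C)C(C)(C)C)/C(CO)=C/I | intermediate
10 | (2R)-2-methylbutanoic acid | CC[C@@H](C)C(=O)O | starting material
11 | [(2E,3R,5E)-3,8-bis{[tert-butyl(dimethyl)silyl]oxy}-2-(iodomethylidene)-6-methyloct-5-en-1-yl] (2R)-2-methylbutanoate | CC(C)(C)[Si](C)(C)OCC/C(C)=C/C[C@@H](O[Si](C)(C)C(C)(C)C)/C(COC(=O)[C@H](C)CC)=C/I | intermediate
12 | [(2E,3R,5E)-3-{[tert-butyl(dimethyl)silyl]oxy}-8-hydroxy-2-(iodomethylidene)-6-methyloct-5-en-1-yl] (2R)-2-methylbutanoate | OCC/C(C)=C/C[C@@H](O[Si](C)(C)C(C)(C)C)/C(COC(=O)[C@H](C)CC)=C/I | intermediate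
13 | [(2E,3R,5E)-3-{[tert-butyl(dimethyl)silyl]oxy}-2-(iodomethylidene)-6-methyl-8-oxooct-5-en-1-yl] (2R)-2-methylbutanoate | O=CC/C(C)=C/C[C@@H](O[Si](C)(C)C(C)(C)C)/C(COC(=O)[C@H](C)CC)=C/I | intermediate
14 | dimethyl itaconate | C=C(CC(=O)OC)C(=O)OC | starting material
15 | 3-(methoxycarbonyl)but-3-enoic acid | C=C(CC(=O)O)C(=O)OC | intermediate
16 | (4R)-4-benzyl-1,3-thiazolidine-2-thione | S=C1N[C@H](Cc2ccccc2)CS1 | starting material
17 | methyl 4-[(4R)-4-benzyl-2-sulfanylidene-1,3-thiazolidin-3-yl]-2-methylidene-4-oxobutanoate | C=C(CC(=O)N1C(=S)SC[C@H]1Cc1ccccc1)C(=O)OC | intermediate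
18 | syn aldol adduct (7R,8S): methyl (3R,4S,6E,9R,10E)-3-{[(4R)-4-benzyl-2-sulfanylidene-1,3-thiazolidin-3-yl]carbonyl}-9-{[tert-butyl(dimethyl)silyl]oxy}-4-hydroxy-11-iodo-6-methyl-2-methylidene-10-({[(2R)-2-methylbutanoyl]oxy}methyl)undeca-6,10-dienoate | COC(=O)C(=C)[C@H]([C@@H](O)C/C(C)=C/C[C@@H](O[Si](C)(C)C(C)(C)C)/C(COC(=O)[C@H](C)CC)=C/I)C(=O)N1C(=S)SC[C@H]1Cc1ccccc1 | intermediate
19 | trans-lactone imide: [(2E,3R,5E)-7-[(2S,3R)-3-{[(4R)-4-benzyl-2-sulfanylidene-1,3-thiazolidin-3-yl]carbonyl}-4-methylidene-5-oxooxolan-2-yl]-3-{[tert-butyl(dimethyl)silyl]oxy}-2-(iodomethylidene)-6-methylhept-5-en-1-yl] (2R)-2-methylbutanoate | C=C1C(=O)O[C@@H](C/C(C)=C/C[C@@H](O[Si](C)(C)C(C)(C)C)/C(COC(=O)[C@H](C)CC)=C/I)[C@@H]1C(=O)N2C(=S)SC[C@H]2Cc3ccccc3 | intermediate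
20 | trans-lactone aldehyde: [(2E,3R,5E)-3-{[tert-butyl(dimethyl)silyl]oxy}-7-[(2S,3R)-3-formyl-4-methylidene-5-oxooxolan-2-yl]-2-(iodomethylidene)-6-methylhept-5-en-1-yl] (2R)-2-methylbutanoate | C=C1C(=O)O[C@@H](C/C(C)=C/C[C@@H](O[Si](C)(C)C(C)(C)C)/C(COC(=O)[C@H](C)CC)=C/I)[C@@H]1C=O | intermediate
21 | alkenylchromium dichloride (iodine of 20 replaced by CrCl2, geometry retained) | C=C1C(=O)O[C@@H](C/C(C)=C/C[C@@H](O[Si](C)(C)C(C)(C)C)/C(COC(=O)[C@H](C)CC)=C/[Cr](Cl)Cl)[C@@H]1C=O | intermediate
22 | (3R,6R,7S,8S)-3-{[tert-butyl(dimethyl)silyl]oxy}-6-hydroxy-15-{[(2R)-2-methylbutanoyl]oxy}germacra-1(10)E,4E,11(13)-trien-12,8-olide | C=C1C(=O)O[C@H]2C/C(C)=C/C[C@@H](O[Si](C)(C)C(C)(C)C)/C(COC(=O)[C@H](C)CC)=C/[C@@H](O)[C@H]12 | intermediate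
23 | (3R,6R,7R,8S)-3-{[tert-butyl(dimethyl)silyl]oxy}-6,15-bis{[(2R)-2-methylbutanoyl]oxy}germacra-1(10)E,4E,11(13)-trien-12,8-olide | C=C1C(=O)O[C@H]2C/C(C)=C/C[C@@H](O[Si](C)(C)C(C)(C)C)/C(COC(=O)[C@H](C)CC)=C/[C@@H](OC(=O)[C@H](C)CC)[C@H]12 | intermediate
24 | (3R,6R,7R,8S)-3-hydroxy-6,15-bis{[(2R)-2-methylbutanoyl]oxy}germacra-1(10)E,4E,11(13)-trien-12,8-olide (CNP0164325.1) | C=C1C(=O)O[C@H]2C/C(C)=C/C[C@@H](O)/C(COC(=O)[C@H](C)CC)=C/[C@@H](OC(=O)[C@H](C)CC)[C@H]12 | target

Total steps: 16. Longest linear sequence: 14 steps (steps 1–8 and 11–16); steps 9 and 10 prepare the aldol partner 17.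

Steps most likely to fail

Step 14. The process at risk is the facial selectivity of the alkenylchromium addition (attack on the other face of the formyl group gives the 6S alcohol). Lesser risks are oligomerisation, epimerisation of the formyl-bearing C7 before closure, and attack of the C6 alkoxide on C12. Fallback: starting from 20, the closure product of the wrong configuration, the 6S alcohol F1, is esterified with acid 10 under Mitsunobu conditions (PPh3, diisopropyl azodicarboxylate, toluene, 0 °C). This inverts C6 and rejoins the route at 23, so that step 15 is not needed.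

Step 13. The process at risk is over-reduction of the lactone or of the C15 ester, or epimerisation and double-bond migration of the β-formyl lactone during work-up. Fallback: starting from 19, NaBH4 (THF/H2O, 0 °C, short reaction time) should cleave the activated imide to the primary alcohol F2 while leaving lactone and ester intact, and Dess–Martin oxidation of F2 (NaHCO3, CH2Cl2, 0 °C) rejoins the route at 20.

Step 3. The process at risk is insufficient enantioselectivity with an enolisable aliphatic aldehyde, or acid-promoted migration of the C1=C10 double bond. Fallback: starting from 4, the MgI2-promoted iodo-aldol with 5 (CH2Cl2, 0 °C) gives the racemic Z-iodo ester F3. Dess–Martin oxidation converts it to the enone F4, and Corey–Bakshi–Shibata reduction ((S)-2-methyl-CBS-oxazaborolidine, catecholborane, toluene, −78 °C) sets C3 by reagent control and rejoins the route at 7.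

Further compounds
F1 | step 14 | (3R,6S,7S,8S)-3-{[tert-butyl(dimethyl)silyl]oxy}-6-hydroxy-15-{[(2R)-2-methylbutanoyl]oxy}germacra-1(10)E,4E,11(13)-trien-12,8-olide (C6 epimer of 22) | C=C1C(=O)O[C@H]2C/C(C)=C/C[C@@H](O[Si](C)(C)C(C)(C)C)/C(COC(=O)[C@H](C)CC)=C/[C@H](O)[C@H]12
F2 | step 13 | [(2E,3R,5E)-3-{[tert-butyl(dimethyl)silyl]oxy}-7-[(2S,3S)-3-(hydroxymethyl)-4-methylidene-5-oxooxolan-2-yl]-2-(iodomethylidene)-6-methylhept-5-en-1-yl] (2R)-2-methylbutanoate | C=C1C(=O)O[C@@H](C/C(C)=C/C[C@@H](O[Si](C)(C)C(C)(C)C)/C(COC(=O)[C@H](C)CC)=C/I)[C@@H]1CO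
F3 | step 3 | ethyl (2Z,5E)-8-{[tert-butyl(dimethyl)silyl]oxy}-3-hydroxy-2-(iodomethylidene)-6-methyloct-5-enoate (racemic) | CC(C)(C)[Si](C)(C)OCC/C(C)=C/CC(O)/C(C(=O)OCC)=C/I
F4 | step 3 | ethyl (2Z,5E)-8-{[tert-butyl(dimethyl)silyl]oxy}-2-(iodomethylidene)-6-methyl-3-oxooct-5-enoate | CC(C)(C)[Si](C)(C)OCC/C(C)=C/CC(=O)/C(C(=O)OCC)=C/I
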